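**Retrosynthetic overview**

1. Numbering: C1 is the CH2OAc carbon, C6 the carbinol carbon, C7 the quaternary ring carbon, C8 and C9 the ring CH2 groups, C10=C11 the ring alkene, and the lactone carbonyl sits on C11. The only ring, the tetrahydrooxepin-7-one, is cut at O–C7 and at C9–C10 in one operation, which splits the target into a C1–C9 half and a C10–C15 acrylate half.
2. O–C7 comes from 7-exo opening of a (6R,7R)-trans-epoxide at its tertiary carbon by the ester carbonyl oxygen, with inversion, which also frees the C6 hydroxyl. C9–C10 comes from a nickel-catalysed reductive coupling of a primary alkyl bromide with a Z-enol triflate.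
3. Enabling feature: the endocyclic C10=C11 bond is cis, so C9 and the carbonyl oxygen lie on the same side and the oxygen reaches C7 through a seven-membered transition state. The ring oxygen on C7 and the hydroxyl on C6 stand anti in the sense of an E-alkene, which is the mark of an epoxide opened with inversion.
4. The bromo epoxide left half is made from geranyl acetate (allylic oxidation of the E-methyl group, methylenation, hydroboration, bromination, Shi epoxidation). The Z-enol triflate right half is made from tert-butyl acetate and 5-bromo-2-methylpent-2-ene (alkylation, formylation, chelation-controlled triflation).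
5. Ring order: nothing but the epoxide is cyclic before step 9; the lactone ring is closed last, and the product of step 9 is the target.

Key step: step 9

Remark on the chemistry: the D-fructose-derived Shi ketone is taken to give the (R,R)-epoxide of an E-trisubstituted alkene, as it does for simple E-alkenes; if the sense were opposite, its enantiomer would be used.

**Route**

Step 1
Reactants: 1 geranyl acetate
Product: 3 (2E,6E)-3,7-dimethyl-8-oxoocta-2,6-dien-1-yl acetate, via 8-hydroxygeranyl acetate 2 (not isolated)
Conditions: SeO2 (0.2 equiv), t-BuOOH, salicylic acid (cat.), CH2Cl2, 23 °C; then MnO2, CH2Cl2, 23 °C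
Reagents that add atoms: tert-butyl hydroperoxide, CC(C)(C)OO (oxygen atom, relayed by catalytic selenium dioxide, O=[Se]=O)
Why: Riley-type allylic oxidation (ene reaction, then [2,3]-sigmatropic shift of the allylseleninic acid) should attack the E-methyl group of the electron-rich terminal alkene and spare the 2,3-alkene that the allylic acetate deactivates, and MnO2 should then oxidise only the allylic alcohol 2 to the enal with the 6E geometry kept.

Step 2
Reactants: 3 (2E,6E)-3,7-dimethyl-8-oxoocta-2,6-dien-1-yl acetate
Product: 4 (2E,6E)-3,7-dimethylnona-2,6,8-trien-1-yl acetate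
Conditions: Ph3PCH3Br, KN(SiMe3)2, THF, −78 → 0 °C
Reagents that add atoms: methyltriphenylphosphonium bromide, C[P+](c1ccccc1)(c1ccccc1)c1ccccc1.[Br-]
Why: Wittig methylenation, in which the non-stabilised ylide should add to the aldehyde much faster than to the acetate at low temperature and leave both E-alkenes untouched.

Step 3
Reactants: 4 (2E,6E)-3,7-dimethylnona-2,6,8-trien-1-yl acetate
Product: 6 (2E,6E)-9-hydroxy-3,7-dimethylnona-2,6-dien-1-yl acetate, via B-alkyl-9-borabicyclononane adduct 5 (not isolated)
Conditions: 9-borabicyclo[3.3.1]nonane (9-BBN), THF, 0 → 23 °C; then H2O2, aq. NaOAc, 0 → 23 °C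
Reagents that add atoms: hydrogen peroxide, OO (hydroxyl oxygen); 9-borabicyclo[3.3.1]nonane, B1C2CCCC1CCC2 (its atoms appear only in 5)
Why: Hydroboration–oxidation, in which the bulky dialkylborane should add only to the monosubstituted vinyl terminus of the diene with boron on the terminal carbon, and acetate-buffered peroxide should oxidise the C–B bond without hydrolysing the ester.

Step 4
Reactants: 6 (2E,6E)-9-hydroxy-3,7-dimethylnona-2,6-dien-1-yl acetate
Product: 7 (2E,6E)-9-bromo-3,7-dimethylnona-2,6-dien-1-yl acetate
Conditions: CBr4, PPh3, CH2Cl2, 0 °C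
Reagents that add atoms: carbon tetrabromide, BrC(Br)(Br)Br
Why: Appel reaction, an SN2 displacement at the primary carbon of the oxyphosphonium intermediate under neutral conditions, so that neither the alkenes nor the acetate should be touched.

Step 5
Reactants: 7 (2E,6E)-9-bromo-3,7-dimethylnona-2,6-dien-1-yl acetate
Product: 8 (2E)-5-[(2R,3R)-3-(2-bromoethyl)-3-methyloxiran-2-yl]-3-methylpent-2-en-1-yl acetate
Conditions: 1,2:4,5-di-O-isopropylidene-β-D-erythro-2,3-hexodiulo-2,6-pyranose (D-fructose-derived Shi ketone, 0.3 equiv), KHSO5 (as 2KHSO5·KHSO4·K2SO4), K2CO3, Bu4NHSO4, MeCN/CH2(OMe)2/aq. Na2B4O7 buffer, 0 °C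
Reagents that add atoms: potassium peroxymonosulfate, [K+].[O-]S(=O)(=O)OO
Why: Shi epoxidation, in which the chiral dioxirane should transfer oxygen through a spiro transition state to one face of the electron-rich E-trisubstituted 6,7-alkene and so set C6 and C7 both as R by reagent control, while the 2,3-alkene is deactivated by the allylic acetate and the alkyl bromide is inert to the dioxirane.

Step 6
Reactants: 9 tert-butyl acetate; 10 5-bromo-2-methylpent-2-ene
Product: 12 tert-butyl 6-methylhept-5-enoate, via lithium enolate of tert-butyl acetate 11 (not isolated)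
Conditions: LiN(i-Pr)2, THF, −78 °C; then 10, DMPU, −78 → 23 °C
Reagents that add atoms: none
Why: Ester enolate alkylation, in which enolate 11 should displace the primary bromide by SN2 with DMPU as promoter, the tert-butyl group suppressing Claisen self-condensation.

Step 7
Reactants: 12 tert-butyl 6-methylhept-5-enoate
Product: 15 tert-butyl 2-formyl-6-methylhept-5-enoate, via sodium ester enolate 13 (not isolated), via sodium enolate of the formyl ester 14 (not isolated)
Conditions: NaH (1.2 equiv), HCO2Et (3 equiv), EtOH (cat.), THF, 0 → 23 °C; cold aq. HCl work-up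
Reagents that add atoms: ethyl formate, CCOC=O
Why: Crossed Claisen condensation (sodium-mediated formylation), in which NaOEt generated from NaH and the catalytic ethanol should form ester enolate 13 reversibly, the non-enolisable formate should acylate it, and irreversible deprotonation of the product to the stabilised sodium enolate 14 should drive the condensation, while the hindered tert-butyl ester resists self-condensation and transesterification; the α-carbon of 15 is configurationally labile and of no consequence.

Step 8
Reactants: 15 tert-butyl 2-formyl-6-methylhept-5-enoate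
Product: 17 tert-butyl (2Z)-6-methyl-2-({[(trifluoromethyl)sulfonyl]oxy}methylidene)hept-5-enoate, via chelated lithium enolate of the formyl ester 16 (not isolated)
Conditions: aq. LiOH, Tf2O, toluene, 5 °C
Reagents that add atoms: trifluoromethanesulfonic anhydride, O=S(=O)(OS(=O)(=O)C(F)(F)F)C(F)(F)F
Why: O-Sulfonylation of the lithium-chelated enolate 16, formed from 15 and LiOH at the phase boundary, in which lithium holds the enolate oxygen cis to the ester carbonyl, should give the Z-enol triflate (chelation-controlled enol triflate formation), and the hindered tert-butyl ester should resist the cold aqueous base.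

Step 9
Reactants: 8 (2E)-5-[(2R,3R)-3-(2-bromoethyl)-3-methyloxiran-2-yl]-3-methylpent-2-en-1-yl acetate; 17 tert-butyl (2Z)-6-methyl-2-({[(trifluoromethyl)sulfonyl]oxy}methylidene)hept-5-enoate
Product: 19 (2E,5R)-5-hydroxy-3-methyl-5-[(2S)-2-methyl-6-(4-methylpent-3-en-1-yl)-7-oxo-2,3,4,7-tetrahydrooxepin-2-yl]pent-2-en-1-yl acetate (CNP0268675.1), via coupled epoxy tert-butyl ester 18 (not isolated)
Conditions: NiBr2·glyme (10 mol%), 4,4'-di-tert-butyl-2,2'-bipyridine (10 mol%), Mn powder (3 equiv), DMA, 23 °C; then filter, exchange DMA for CH2Cl2, (+)-10-camphorsulfonic acid (CSA, 0.3 equiv), 0 → 23 °C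
Reagents that add atoms: none
Why: In the first stage zerovalent nickel should insert into the C–OTf bond of 17 with retention of the Z geometry, a monovalent nickel species should abstract bromine from 8, and the primary C9 radical should be captured by the alkenylnickel species, which reductively eliminates to the C9–C10 bond of 18; this radical pathway leaves the epoxide and the acetate alone. On addition of CSA the carbonyl oxygen of the tert-butyl ester, held cis to C9 by the Z double bond, should attack the protonated epoxide at its tertiary carbon C7, and the resulting tert-butyl oxocarbenium ion loses isobutene, which closes the oxepinone ring in the 7-exo-tet mode (the epoxide C–O bond that breaks lies outside the new ring). The closest known reaction types are the nickel-catalysed reductive cross-electrophile coupling of alkenyl triflates with primary alkyl bromides and the Brønsted-acid-mediated lactonisation of epoxy tert-butyl esters. C7 is set by stereospecific inversion of the 7R epoxide carbon to 7S, and C6 keeps its epoxide C–O bond and stays R. The step needs retention of the Z-alkene, secured by the configurational stability of the alkenylnickel species at 23 °C and by the fact that only the Z isomer can lactonise; it needs attack at C7 and not at C6, secured by the better cation stabilisation at the tertiary carbon and the 7-exo over 8-endo preference. It also needs the ester and not the 2,3-alkene to act as internal nucleophile, secured by the allylic acetate that deactivates that alkene.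

**Compound list**

1 | geranyl acetate, (2E)-3,7-dimethylocta-2,6-dien-1-yl acetate | CC(C)=CCC/C(C)=C/COC(C)=O | starting material
2 | (2E,6E)-8-hydroxy-3,7-dimethylocta-2,6-dien-1-yl acetate (8-hydroxygeranyl acetate) | OC/C(C)=C/CC/C(C)=C/COC(C)=O | intermediate
3 | (2E,6E)-3,7-dimethyl-8-oxoocta-2,6-dien-1-yl acetate | O=C/C(C)=C/CC/C(C)=C/COC(C)=O | intermediate
4 | (2E,6E)-3,7-dimethylnona-2,6,8-trien-1-yl acetate | C=C/C(C)=C/CC/C(C)=C/COC(C)=O | intermediate
5 | (2E,6E)-9-(9-borabicyclo[3.3.1]nonan-9-yl)-3,7-dimethylnona-2,6-dien-1-yl acetate | B1(CC/C(C)=C/CC/C(C)=C/COC(C)=O)C2CCCC1CCC2 | intermediate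
6 | (2E,6E)-9-hydroxy-3,7-dimethylnona-2,6-dien-1-yl acetate | OCC/C(C)=C/CC/C(C)=C/COC(C)=O | intermediate
7 | (2E,6E)-9-bromo-3,7-dimethylnona-2,6-dien-1-yl acetate | BrCC/C(C)=C/CC/C(C)=C/COC(C)=O | intermediate
8 | (2E)-5-[(2R,3R)-3-(2-bromoethyl)-3-methyloxiran-2-yl]-3-methylpent-2-en-1-yl acetate | BrCC[C@@]1(C)O[C@@H]1CC/C(C)=C/COC(C)=O | intermediate
9 | tert-butyl acetate | CC(=O)OC(C)(C)C | starting material
10 | 5-bromo-2-methylpent-2-ene | CC(C)=CCCBr | starting material
11 | lithium 1-tert-butoxyethen-1-olate (lithium enolate of 9) | [Li+].[O-]C(=C)OC(C)(C)C | intermediate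
12 | tert-butyl 6-methylhept-5-enoate | CC(C)=CCCCC(=O)OC(C)(C)C | intermediate
13 | sodium (1Z)-1-tert-butoxy-6-methylhepta-1,5-dien-1-olate (sodium enolate of 12, drawn as one geometric isomer; its geometry has no bearing on the route) | [Na+].[O-]/C(OC(C)(C)C)=C/CCC=C(C)C | intermediate
14 | sodium (1Z)-2-(tert-butoxycarbonyl)-6-methylhepta-1,5-dien-1-olate (sodium enolate of 15, drawn as the chelated isomer) | [Na+].[O-]/C=C(/CCC=C(C)C)C(=O)OC(C)(C)C | intermediate
15 | tert-butyl 2-formyl-6-methylhept-5-enoate (racemic, enolisable α-carbon; drawn as the aldehyde tautomer) | CC(C)=CCCC(C=O)C(=O)OC(C)(C)C | intermediate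
16 | lithium (1Z)-2-(tert-butoxycarbonyl)-6-methylhepta-1,5-dien-1-olate (chelated lithium enolate of 15) | [Li+].[O-]/C=C(/CCC=C(C)C)C(=O)OC(C)(C)C | intermediate
17 | tert-butyl (2Z)-6-methyl-2-({[(trifluoromethyl)sulfonyl]oxy}methylidene)hept-5-enoate | CC(C)=CCC/C(=C/OS(=O)(=O)C(F)(F)F)C(=O)OC(C)(C)C | intermediate
18 | tert-butyl (2Z)-5-[(2R,3R)-3-[(3E)-5-acetoxy-3-methylpent-3-en-1-yl]-2-methyloxiran-2-yl]-2-(4-methylpent-3-en-1-yl)pent-2-enoate | CC(C)=CCC/C(=C/CC[C@@]1(C)O[C@@H]1CC/C(C)=C/COC(C)=O)C(=O)OC(C)(C)C | intermediate
19 | (2E,5R)-5-hydroxy-3-methyl-5-[(2S)-2-methyl-6-(4-methylpent-3-en-1-yl)-7-oxo-2,3,4,7-tetrahydrooxepin-2-yl]pent-2-en-1-yl acetate (CNP0268675.1) | CC(=O)OC/C=C(\C)CC[C@@H](O)[C@]1(C)CCC=C(CCC=C(C)C)C(=O)O1 | target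

**Step count and risks**

Total step count: 9. Longest linear sequence: 6 steps (steps 1, 2, 3, 4, 5 and 9); the right half takes steps 6 to 8.

Steps most likely to fail:

Step 9. What may go wrong: loss of the Z geometry at the alkenylnickel stage or through a competing radical addition–elimination at the enol triflate; reductive homodimerisation of either partner; oxidative addition of zerovalent nickel into the allylic acetate; opening of the epoxide by bromide under the Lewis acidity of the manganese salts; and, in the acid stage, capture of the activated epoxide by the 2,3-alkene or a hydride shift in place of attack by the ester carbonyl. Fallback: the union would be done by polar organometallic chemistry in isolated stages. Setting out from 8, Finkelstein exchange (NaI, acetone) should give (2E)-5-[(2R,3R)-3-(2-iodoethyl)-3-methyloxiran-2-yl]-3-methylpent-2-en-1-yl acetate F1, and zinc insertion (Zn dust, LiCl, THF, 25 °C) should give {2-[(2R,3R)-3-[(3E)-5-acetoxy-3-methylpent-3-en-1-yl]-2-methyloxiran-2-yl]ethyl}zinc iodide F2. A stereoretentive Negishi coupling of this reagent with 17 (Pd(PPh3)4, THF, 23 °C) should give 18, where the fallback comes back to the route; 18 would then be isolated, purified and lactonised in a separate operation (CSA, CH2Cl2) to 19.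

Step 5. What may go wrong: incomplete discrimination between the two trisubstituted alkenes, insufficient facial selectivity of the dioxirane, and hydrolysis of the acetate in the basic aqueous medium. Fallback: the epoxide would be installed by a hydroxyl-directed metal-catalysed epoxidation before bromination. Setting out from 6, vanadium-catalysed asymmetric epoxidation of the homoallylic alcohol (VO(Oi-Pr)3, chiral bishydroxamic acid ligand of the appropriate hand, cumene hydroperoxide, toluene, 0 °C) should give (2E)-5-[(2R,3R)-3-(2-hydroxyethyl)-3-methyloxiran-2-yl]-3-methylpent-2-en-1-yl acetate F3, the directing hydroxyl securing the 6,7-site. Appel bromination (CBr4, PPh3, 2,6-lutidine, CH2Cl2, 0 °C) should then give 8, where the fallback comes back to the route.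

Step 1. What may go wrong: low conversion, over-oxidation and competing oxidation at the allylic CH2 positions. Fallback: the enal would be built by cleavage and olefination. Setting out from 1, epoxidation of the more electron-rich 6,7-alkene (mCPBA, CH2Cl2, 0 °C) should give racemic (2E)-5-(3,3-dimethyloxiran-2-yl)-3-methylpent-2-en-1-yl acetate F4, and periodate cleavage (H5IO6, THF/H2O, 0 °C) should give (2E)-3-methyl-6-oxohex-2-en-1-yl acetate F5. An E-selective Wittig reaction with the stabilised ylide 2-(triphenylphosphoranylidene)propanal (toluene, 80 °C) should then give 3, where the fallback comes back to the route.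

**Further compounds**

F1 | step 9 | (2E)-5-[(2R,3R)-3-(2-iodoethyl)-3-methyloxiran-2-yl]-3-methylpent-2-en-1-yl acetate | ICC[C@@]1(C)O[C@@H]1CC/C(C)=C/COC(C)=O
F2 | step 9 | {2-[(2R,3R)-3-[(3E)-5-acetoxy-3-methylpent-3-en-1-yl]-2-methyloxiran-2-yl]ethyl}zinc iodide | I[Zn]CC[C@@]1(C)O[C@@H]1CC/C(C)=C/COC(C)=O
F3 | step 5 | (2E)-5-[(2R,3R)-3-(2-hydroxyethyl)-3-methyloxiran-2-yl]-3-methylpent-2-en-1-yl acetate | OCC[C@@]1(C)O[C@@H]1CC/C(C)=C/COC(C)=O
F4 | step 1 | rac-(2E)-5-(3,3-dimethyloxiran-2-yl)-3-methylpent-2-en-1-yl acetate | CC1(C)OC1CC/C(C)=C/COC(C)=O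
F5 | step 1 | (2E)-3-methyl-6-oxohex-2-en-1-yl acetate | O=CCC/C(C)=C/COC(C)=O
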